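**Retrosynthetic overview**

1. The C40 polyene is cut at C8–C9 and C8'–C9' into a symmetric C18 heptaene bis(pinacol boronate) and two C11 ethynyl oxiranes; the cyclohexane rings come with β-cyclocitral and ketoisophorone.
2. Each 2,5-dihydrofuran ring is made from its ethynyl oxirane by SN2' alkenylation to an α-hydroxyallene and 5-endo O→C8 cyclisation, so the oxirane configuration is relayed through the allene axis into C8 or C8'.
3. The metal decides the relay: zerovalent palladium (anti SN2') gives the cis C5-methyl/C8-chain ring of the unhydroxylated end, and monovalent rhodium (syn SN2') gives the trans ring of the hydroxylated end.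
4. Enabling feature: the C5'–C6' oxirane is propargylic to C7'≡C8', so its opening leaves the tertiary C5' hydroxyl 1,3 to C8' across the C6'=C7'=C8' allene, ready to close the ring O–C5'–C6'=C7'–C8'; the oxirane ring and the alkyne oxidation level are temporary and are consumed in that step.
5. Ring order: cyclohexane rings (starting materials), temporary oxiranes (steps 7 and 17), left dihydrofuran (step 11), right dihydrofuran last (step 21); C5 and C5' come from Sharpless epoxidations, C3' from an asymmetric transfer hydrogenation.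

Key step: step 21

Remark: positions are given in carotenoid numbering with primed locants for the hydroxylated half; ethyl but-2-ynoate, the C10 dialdehyde, β-cyclocitral and ketoisophorone are taken as commercial.

**Route**

Step 1
Reactants: 1 ethyl but-2-ynoate
Product: 2 ethyl (2Z)-3-(4,4,5,5-tetramethyl-1,3,2-dioxaborolan-2-yl)but-2-enoate
Conditions: B2pin2 (1.1 equiv), CuCl (3 mol %), Xantphos (3 mol %), NaOt-Bu (6 mol %), MeOH (2 equiv), THF, 25 °C
Reagents that add atoms: bis(pinacolato)diboron CC1(C)OB(OC1(C)C)B1OC(C)(C)C(C)(C)O1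
Why: Copper-catalysed conjugate borylation of the ynoate adds copper and boron syn across the triple bond and protonation leaves boron on the β-carbon cis to hydrogen, which fixes boron trans to the future C11.

Step 2
Reactants: 2 ethyl (2Z)-3-(4,4,5,5-tetramethyl-1,3,2-dioxaborolan-2-yl)but-2-enoate
Product: 3 (2Z)-3-(4,4,5,5-tetramethyl-1,3,2-dioxaborolan-2-yl)but-2-en-1-ol
Conditions: i-Bu2AlH (2.3 equiv), CH2Cl2, −78 °C; aqueous Rochelle salt
Reagents that add atoms: none
Why: Ester reduction with i-Bu2AlH at low temperature should give the allylic alcohol without touching the pinacol boronate or the double-bond geometry.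

Step 3
Reactants: 3 (2Z)-3-(4,4,5,5-tetramethyl-1,3,2-dioxaborolan-2-yl)but-2-en-1-ol
Product: 4 2-[(2Z)-4-bromobut-2-en-2-yl]-4,4,5,5-tetramethyl-1,3,2-dioxaborolane
Conditions: CBr4 (1.2 equiv), PPh3 (1.25 equiv), CH2Cl2, 0 °C
Reagents that add atoms: carbon tetrabromide BrC(Br)(Br)Br
Why: Appel bromination converts the primary allylic alcohol to the bromide under neutral conditions that the alkenyl boronate tolerates.

Step 4
Reactants: 4 2-[(2Z)-4-bromobut-2-en-2-yl]-4,4,5,5-tetramethyl-1,3,2-dioxaborolane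
Product: 5 diethyl [(2Z)-3-(4,4,5,5-tetramethyl-1,3,2-dioxaborolan-2-yl)but-2-en-1-yl]phosphonate
Conditions: P(OEt)3 (3 equiv, neat), 90 °C
Reagents that add atoms: triethyl phosphite CCOP(OCC)OCC
Why: Michaelis–Arbuzov reaction of the primary allylic bromide gives the allylic phosphonate.

Step 5
Reactants: 5 diethyl [(2Z)-3-(4,4,5,5-tetramethyl-1,3,2-dioxaborolan-2-yl)but-2-en-1-yl]phosphonate (2.2 equiv); 6 (2E,4E,6E)-2,7-dimethylocta-2,4,6-trienedial
Product: 7 2,2'-[(2Z,4E,6E,8E,10E,12E,14Z)-6,11-dimethylhexadeca-2,4,6,8,10,12,14-heptaene-2,15-diyl]bis(4,4,5,5-tetramethyl-1,3,2-dioxaborolane) (C18 bis-boronate, chain all-trans, boron trans to the chain at both ends)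
Conditions: NaN(SiMe3)2 (2.15 equiv), THF, −78 °C; then 6, −78 → 0 °C, dark
Reagents that add atoms: none
Why: Twofold Horner–Wadsworth–Emmons olefination of the symmetric dialdehyde with the allylic phosphonate anion should form the C11=C12 and C11'=C12' double bonds E-selectively before any sensitive end group is present.

Step 6
Reactants: 8 2,6,6-trimethylcyclohex-1-ene-1-carbaldehyde (β-cyclocitral)
Product: 9 (2,6,6-trimethylcyclohex-1-en-1-yl)methanol (β-cyclogeraniol)
Conditions: NaBH4 (0.5 equiv), MeOH, 0 °C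
Reagents that add atoms: none
Why: 1,2-Reduction of the hindered enal gives the allylic alcohol needed for a directed asymmetric epoxidation.

Step 7
Reactants: 9 (2,6,6-trimethylcyclohex-1-en-1-yl)methanol
Product: 10 [(1R,6R)-2,2,6-trimethyl-7-oxabicyclo[4.1.0]heptan-1-yl]methanol
Conditions: Ti(Oi-Pr)4 (0.5 equiv), D-(−)-diethyl tartrate (0.6 equiv), t-BuOOH (2 equiv), 4 Å molecular sieves, CH2Cl2, −20 °C
Reagents that add atoms: tert-butyl hydroperoxide CC(C)(C)OO
Why: Sharpless asymmetric epoxidation of the tetrasubstituted allylic alcohol, in which the D-(−)-tartrate complex delivers oxygen to one face and sets both oxirane centres, including the future C5 (R).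

Step 8
Reactants: 10 [(1R,6R)-2,2,6-trimethyl-7-oxabicyclo[4.1.0]heptan-1-yl]methanol
Product: 11 (1S,6R)-2,2,6-trimethyl-7-oxabicyclo[4.1.0]heptane-1-carbaldehyde
Conditions: Dess–Martin periodinane (1.3 equiv), NaHCO3, CH2Cl2, 0 → 25 °C
Reagents that add atoms: none
Why: Dess–Martin oxidation gives the epoxy aldehyde, which has no α-hydrogen and cannot epimerise.

Step 9
Reactants: 11 (1S,6R)-2,2,6-trimethyl-7-oxabicyclo[4.1.0]heptane-1-carbaldehyde
Product: 12 (1R,6R)-1-ethynyl-2,2,6-trimethyl-7-oxabicyclo[4.1.0]heptane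
Conditions: dimethyl (1-diazo-2-oxopropyl)phosphonate (1.5 equiv), K2CO3 (2 equiv), MeOH, 0 → 25 °C
Reagents that add atoms: dimethyl (1-diazo-2-oxopropyl)phosphonate COP(=O)(OC)C(=[N+]=[N-])C(C)=O
Why: Seyferth–Gilbert homologation with the Ohira–Bestmann reagent converts the aldehyde to the terminal alkyne under mild carbonate conditions that the oxirane tolerates.

Step 10
Reactants: 12 (1R,6R)-1-ethynyl-2,2,6-trimethyl-7-oxabicyclo[4.1.0]heptane; 7 C18 bis-boronate (3 equiv, excess recovered)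
Product: 13 (5R,6R)-9'-(4,4,5,5-tetramethyl-1,3,2-dioxaborolan-2-yl)-6,7-didehydro-5,6-dihydro-9'-apo-β-caroten-5-ol (C29 allenol boronate, allene axis R, chain all-trans)
Conditions: Pd(PPh3)4 (5 mol %), dioxane/H2O (10:1), 60 °C, dark
Reagents that add atoms: none
Why: Palladium-catalysed SN2' coupling of an alkynyl oxirane with an alkenylboron reagent, in which zerovalent palladium attacks C8 anti to the propargylic C6–O bond and transmetalation/reductive elimination with retention place the polyenyl group anti to the departed oxygen, so the oxirane configuration is relayed into the allene axis while C5 stays untouched and the excess of 7 favours single coupling.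

Step 11
Reactants: 13 C29 allenol boronate
Product: 14 (5R,8S)-9'-(4,4,5,5-tetramethyl-1,3,2-dioxaborolan-2-yl)-5,8-epoxy-5,8-dihydro-9'-apo-β-carotene (C29 furanoid boronate)
Conditions: AgNO3 (20 mol %), CaCO3 (1 equiv), acetone/THF/H2O, 25 °C, dark
Reagents that add atoms: none
Why: Silver-promoted 5-endo cycloisomerisation of the α-hydroxyallene, in which the C5 hydroxyl adds to C8 in the ring plane while hydrogen and the chain on C8 keep their sides, so the allene axis sets C8 as S with the chain cis to the C5 methyl.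

Step 12
Reactants: 15 2,6,6-trimethylcyclohex-2-ene-1,4-dione (ketoisophorone)
Product: 16 (4R)-4-hydroxy-2,6,6-trimethylcyclohex-2-en-1-one
Conditions: RuCl(p-cymene)[(R,R)-TsDPEN] (0.5 mol %), HCO2H/Et3N (5:2), CH2Cl2, 25 °C
Reagents that add atoms: none
Why: Noyori-type asymmetric transfer hydrogenation reduces the unhindered C4 carbonyl chemoselectively and the (R,R) ligand should set the 4R carbinol centre, the future C3'.

Step 13
Reactants: 16 (4R)-4-hydroxy-2,6,6-trimethylcyclohex-2-en-1-one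
Product: 17 (4R)-4-[(tert-butyldimethylsilyl)oxy]-2,6,6-trimethylcyclohex-2-en-1-one
Conditions: TBSCl (1.2 equiv), imidazole (2.5 equiv), DMF, 25 °C
Reagents that add atoms: tert-butyldimethylsilyl chloride CC(C)(C)[Si](C)(C)Cl
Why: Standard silylation protects the secondary alcohol for the enolate and organometallic steps.

Step 14
Reactants: 17 (4R)-4-[(tert-butyldimethylsilyl)oxy]-2,6,6-trimethylcyclohex-2-en-1-one
Product: 19 (4S)-4-[(tert-butyldimethylsilyl)oxy]-2,6,6-trimethylcyclohex-1-en-1-yl trifluoromethanesulfonate, via lithium enolate 18 (not isolated)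
Conditions: LiBH(s-Bu)3 (1.1 equiv), THF, −78 °C; then PhNTf2 (1.2 equiv), −78 → 0 °C
Reagents that add atoms: N-phenylbis(trifluoromethanesulfonimide) O=S(=O)(N(c1ccccc1)S(=O)(=O)C(F)(F)F)C(F)(F)F
Why: Conjugate hydride reduction of the enone generates the enolate regiospecifically on the methyl-bearing side and O-triflation traps it as the tetrasubstituted enol triflate (reductive triflation).

Step 15
Reactants: 19 (4S)-4-[(tert-butyldimethylsilyl)oxy]-2,6,6-trimethylcyclohex-1-en-1-yl trifluoromethanesulfonate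
Product: 20 methyl (4S)-4-[(tert-butyldimethylsilyl)oxy]-2,6,6-trimethylcyclohex-1-ene-1-carboxylate
Conditions: Pd(OAc)2 (5 mol %), dppp (5 mol %), CO (1 atm), MeOH, Et3N (2 equiv), DMF, 70 °C
Reagents that add atoms: carbon monoxide [C-]#[O+]; methanol CO
Why: Palladium-catalysed methoxycarbonylation of the enol triflate installs the future C7' as an ester.

Step 16
Reactants: 20 methyl (4S)-4-[(tert-butyldimethylsilyl)oxy]-2,6,6-trimethylcyclohex-1-ene-1-carboxylate
Product: 21 [(4S)-4-[(tert-butyldimethylsilyl)oxy]-2,6,6-trimethylcyclohex-1-en-1-yl]methanol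
Conditions: i-Bu2AlH (2.5 equiv), CH2Cl2, −78 → 0 °C
Reagents that add atoms: none
Why: Reduction of the hindered conjugated ester with i-Bu2AlH gives the allylic alcohol.

Step 17
Reactants: 21 [(4S)-4-[(tert-butyldimethylsilyl)oxy]-2,6,6-trimethylcyclohex-1-en-1-yl]methanol
Product: 22 [(1S,4R,6S)-4-[(tert-butyldimethylsilyl)oxy]-2,2,6-trimethyl-7-oxabicyclo[4.1.0]heptan-1-yl]methanol
Conditions: Ti(Oi-Pr)4 (0.5 equiv), L-(+)-diethyl tartrate (0.6 equiv), t-BuOOH (2 equiv), 4 Å molecular sieves, CH2Cl2, −20 °C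
Reagents that add atoms: tert-butyl hydroperoxide CC(C)(C)OO
Why: Sharpless asymmetric epoxidation with L-(+)-tartrate puts the oxirane oxygen on the face anti to the silyloxy group (reagent control, expected to be matched with the substrate), which sets C5' (S) and makes the oxirane trans to the C3' oxygen.

Step 18
Reactants: 22 [(1S,4R,6S)-4-[(tert-butyldimethylsilyl)oxy]-2,2,6-trimethyl-7-oxabicyclo[4.1.0]heptan-1-yl]methanol
Product: 23 (1R,4R,6S)-4-[(tert-butyldimethylsilyl)oxy]-2,2,6-trimethyl-7-oxabicyclo[4.1.0]heptane-1-carbaldehyde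
Conditions: Dess–Martin periodinane (1.3 equiv), NaHCO3, CH2Cl2, 0 → 25 °C
Reagents that add atoms: none
Why: Dess–Martin oxidation gives the configurationally fixed epoxy aldehyde.

Step 19
Reactants: 23 (1R,4R,6S)-4-[(tert-butyldimethylsilyl)oxy]-2,2,6-trimethyl-7-oxabicyclo[4.1.0]heptane-1-carbaldehyde
Product: 24 (1S,4R,6S)-4-[(tert-butyldimethylsilyl)oxy]-1-ethynyl-2,2,6-trimethyl-7-oxabicyclo[4.1.0]heptane
Conditions: dimethyl (1-diazo-2-oxopropyl)phosphonate (1.5 equiv), K2CO3 (2 equiv), MeOH, 0 → 25 °C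
Reagents that add atoms: dimethyl (1-diazo-2-oxopropyl)phosphonate COP(=O)(OC)C(=[N+]=[N-])C(C)=O
Why: Seyferth–Gilbert homologation with the Ohira–Bestmann reagent gives the terminal alkyne without affecting the oxirane or the silyl ether.

Step 20
Reactants: 24 (1S,4R,6S)-4-[(tert-butyldimethylsilyl)oxy]-1-ethynyl-2,2,6-trimethyl-7-oxabicyclo[4.1.0]heptane
Product: 25 (1S,4R,6S)-1-ethynyl-2,2,6-trimethyl-7-oxabicyclo[4.1.0]heptan-4-ol
Conditions: Bu4NF (1.2 equiv), THF, 0 → 25 °C
Reagents that add atoms: none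
Why: Fluoride cleaves the silyl ether while the oxirane and the alkyne are inert, so no protecting group has to be removed after the key step.

Step 21
Reactants: 14 C29 furanoid boronate; 25 (1S,4R,6S)-1-ethynyl-2,2,6-trimethyl-7-oxabicyclo[4.1.0]heptan-4-ol (1.2 equiv)
Product: 27 (5R,8S,3'R,5'S,8'S)-5,8:5',8'-diepoxy-5,8,5',8'-tetrahydro-β,β-caroten-3'-ol (target CNP0406432.1), via C40 allenediol 26 (not isolated)
Conditions: [Rh(OH)(cod)]2 (5 mol %), THF/H2O (20:1), 25 °C, dark; then AgNO3 (0.5 equiv), CaCO3, acetone, 25 °C, dark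
Reagents that add atoms: none
Why: Proposed new method: an alkenylrhodium species formed by transmetalation of boronate 14 should add syn across the terminal alkyne of 25 with carbon–carbon bond formation at the unhindered C8' and rhodium at C7' next to the oxirane, and syn β-oxygen elimination should then open the oxirane to allenediol 26 with the polyenyl group on the side of the departed oxygen (syn SN2'); the closest known reaction type is the rhodium-catalysed syn-selective reaction of alkynyl oxiranes with arylboronic acids, extended here to a polyenyl pinacol boronate and a terminal alkyne. In the same flask AgNO3 activates the C7'=C8' bond of the α-hydroxyallene and the C5' hydroxyl closes the ring O–C5'–C6'=C7'–C8' by a 5-endo cyclisation onto the allene terminus, a mode established for α-allenols. The only new stereocentre, C8', is fixed by axis-to-centre chirality transfer, because oxygen attacks in the plane of C1'–C6'–C5' while hydrogen and the chain on C8' keep their sides, so the 6'R axis gives 8'S with the chain trans to the C5' methyl. The step needs syn and not anti SN2' selectivity (the anti mode of zerovalent palladium would lead to the 8'-epimer), regioselective carborhodation, and closure by the C5' and not the C3' oxygen. These are secured by coordination of the oxirane oxygen to rhodium, by the fully substituted C6' that blocks bond formation at C7', and by the trans C3' hydroxyl, which cannot reach the allene.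

**Compound list**

1 | ethyl but-2-ynoate | CC#CC(=O)OCC | starting material
2 | ethyl (2Z)-3-(4,4,5,5-tetramethyl-1,3,2-dioxaborolan-2-yl)but-2-enoate | CCOC(=O)/C=C(\C)B1OC(C)(C)C(C)(C)O1 | intermediate
3 | (2Z)-3-(4,4,5,5-tetramethyl-1,3,2-dioxaborolan-2-yl)but-2-en-1-ol | OC/C=C(\C)B1OC(C)(C)C(C)(C)O1 | intermediate
4 | 2-[(2Z)-4-bromobut-2-en-2-yl]-4,4,5,5-tetramethyl-1,3,2-dioxaborolane | BrC/C=C(\C)B1OC(C)(C)C(C)(C)O1 | intermediate
5 | diethyl [(2Z)-3-(4,4,5,5-tetramethyl-1,3,2-dioxaborolan-2-yl)but-2-en-1-yl]phosphonate | CCOP(=O)(OCC)C/C=C(\C)B1OC(C)(C)C(C)(C)O1 | intermediate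
6 | (2E,4E,6E)-2,7-dimethylocta-2,4,6-trienedial | O=C/C(C)=C/C=C/C=C(\C)C=O | starting material
7 | 2,2'-[(2Z,4E,6E,8E,10E,12E,14Z)-6,11-dimethylhexadeca-2,4,6,8,10,12,14-heptaene-2,15-diyl]bis(4,4,5,5-tetramethyl-1,3,2-dioxaborolane) | CC1(C)OB(OC1(C)C)/C(C)=C/C=C/C(C)=C/C=C/C=C(C)/C=C/C=C(\C)B1OC(C)(C)C(C)(C)O1 | intermediate
8 | 2,6,6-trimethylcyclohex-1-ene-1-carbaldehyde (β-cyclocitral) | O=CC1=C(C)CCCC1(C)C | starting material
9 | (2,6,6-trimethylcyclohex-1-en-1-yl)methanol | OCC1=C(C)CCCC1(C)C | intermediate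
10 | [(1R,6R)-2,2,6-trimethyl-7-oxabicyclo[4.1.0]heptan-1-yl]methanol | OC[C@@]12O[C@]1(C)CCCC2(C)C | intermediate
11 | (1S,6R)-2,2,6-trimethyl-7-oxabicyclo[4.1.0]heptane-1-carbaldehyde | O=C[C@@]12O[C@]1(C)CCCC2(C)C | intermediate
12 | (1R,6R)-1-ethynyl-2,2,6-trimethyl-7-oxabicyclo[4.1.0]heptane | C#C[C@@]12O[C@]1(C)CCCC2(C)C | intermediate
13 | (5R,6R)-9'-(4,4,5,5-tetramethyl-1,3,2-dioxaborolan-2-yl)-6,7-didehydro-5,6-dihydro-9'-apo-β-caroten-5-ol (allene axis R) | CC(/C=C/C=C(\C)C([H])=[C@@]=C1C(C)(C)CCC[C@@]1(C)O)=C\C=C\C=C(C)\C=C\C=C(/C)B1OC(C)(C)C(C)(C)O1 | intermediate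
14 | (5R,8S)-9'-(4,4,5,5-tetramethyl-1,3,2-dioxaborolan-2-yl)-5,8-epoxy-5,8-dihydro-9'-apo-β-carotene | CC(/C=C/C=C(\C)[C@@H]1C=C2C(C)(C)CCC[C@@]2(C)O1)=C\C=C\C=C(C)\C=C\C=C(/C)B1OC(C)(C)C(C)(C)O1 | intermediate
15 | 2,6,6-trimethylcyclohex-2-ene-1,4-dione (ketoisophorone) | CC1=CC(=O)CC(C)(C)C1=O | starting material
16 | (4R)-4-hydroxy-2,6,6-trimethylcyclohex-2-en-1-one | O=C1C(C)=C[C@H](O)CC1(C)C | intermediate
17 | (4R)-4-[(tert-butyldimethylsilyl)oxy]-2,6,6-trimethylcyclohex-2-en-1-one | O=C1C(C)=C[C@H](O[Si](C)(C)C(C)(C)C)CC1(C)C | intermediate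
18 | lithium (4S)-4-[(tert-butyldimethylsilyl)oxy]-2,6,6-trimethylcyclohex-1-en-1-olate | [Li+].[O-]C1=C(C)C[C@H](O[Si](C)(C)C(C)(C)C)CC1(C)C | intermediate
19 | (4S)-4-[(tert-butyldimethylsilyl)oxy]-2,6,6-trimethylcyclohex-1-en-1-yl trifluoromethanesulfonate | FC(F)(F)S(=O)(=O)OC1=C(C)C[C@H](O[Si](C)(C)C(C)(C)C)CC1(C)C | intermediate
20 | methyl (4S)-4-[(tert-butyldimethylsilyl)oxy]-2,6,6-trimethylcyclohex-1-ene-1-carboxylate | COC(=O)C1=C(C)C[C@H](O[Si](C)(C)C(C)(C)C)CC1(C)C | intermediate
21 | [(4S)-4-[(tert-butyldimethylsilyl)oxy]-2,6,6-trimethylcyclohex-1-en-1-yl]methanol | OCC1=C(C)C[C@H](O[Si](C)(C)C(C)(C)C)CC1(C)C | intermediate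
22 | [(1S,4R,6S)-4-[(tert-butyldimethylsilyl)oxy]-2,2,6-trimethyl-7-oxabicyclo[4.1.0]heptan-1-yl]methanol | OC[C@]12O[C@@]1(C)C[C@H](O[Si](C)(C)C(C)(C)C)CC2(C)C | intermediate
23 | (1R,4R,6S)-4-[(tert-butyldimethylsilyl)oxy]-2,2,6-trimethyl-7-oxabicyclo[4.1.0]heptane-1-carbaldehyde | O=C[C@]12O[C@@]1(C)C[C@H](O[Si](C)(C)C(C)(C)C)CC2(C)C | intermediate
24 | (1S,4R,6S)-4-[(tert-butyldimethylsilyl)oxy]-1-ethynyl-2,2,6-trimethyl-7-oxabicyclo[4.1.0]heptane | C#C[C@]12O[C@@]1(C)C[C@H](O[Si](C)(C)C(C)(C)C)CC2(C)C | intermediate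
25 | (1S,4R,6S)-1-ethynyl-2,2,6-trimethyl-7-oxabicyclo[4.1.0]heptan-4-ol | C#C[C@]12O[C@@]1(C)C[C@H](O)CC2(C)C | intermediate
26 | (5R,8S,3'R,5'S,6'R)-5,8-epoxy-6',7'-didehydro-5,8,5',6'-tetrahydro-β,β-carotene-3',5'-diol (allene axis R) | CC(/C=C/C=C(\C)[C@@H]1C=C2C(C)(C)CCC[C@@]2(C)O1)=C\C=C\C=C(C)\C=C\C=C(/C)C([H])=[C@@]=C1C(C)(C)C[C@@H](O)C[C@]1(C)O | intermediate
27 | (5R,8S,3'R,5'S,8'S)-5,8:5',8'-diepoxy-5,8,5',8'-tetrahydro-β,β-caroten-3'-ol (CNP0406432.1) | CC(/C=C/C=C(\C)[C@@H]1C=C2C(C)(C)CCC[C@@]2(C)O1)=C\C=C\C=C(C)\C=C\C=C(/C)[C@@H]1C=C2C(C)(C)C[C@@H](O)C[C@]2(C)O1 | target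

**Step count and risks**

Total steps: 21. Longest linear sequence: 10 steps (15 → 25 through steps 12–20, then step 21).

Steps most likely to fail:

Step 21 (Proposed new method). The polyenylrhodium species may be protonated before it adds to the alkyne, may add with the wrong regiochemistry at the terminal alkyne, or the syn course of the oxirane opening may be eroded, which would lower the yield or scramble C8'. The fallback uses known chemistry, sets out from 25 and 14 and returns to the route at 27. Alkyne 25 is iodinated (N-iodosuccinimide, catalytic AgNO3, acetone) to (1S,4R,6S)-1-(iodoethynyl)-2,2,6-trimethyl-7-oxabicyclo[4.1.0]heptan-4-ol F1. Suzuki–Miyaura coupling of 14 with F1 (Pd(PPh3)4, K3PO4, THF/H2O, 25 °C) should give the C40 alkynyl oxirane (5R,8S,3'R,5'S,6'S)-5,8:5',6'-diepoxy-7',8'-didehydro-5,8,5',6'-tetrahydro-β,β-caroten-3'-ol F2. Palladium-catalysed transfer hydrogenolysis of F2 (Pd2(dba)3·CHCl3, PBu3, HCO2H/Et3N, THF) delivers hydride to C8' anti to the propargylic C–O bond, which places the chain on the side of the departed oxygen and gives the same allenediol 26. Cyclisation of 26 with AgNO3/CaCO3 then gives 27.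

Step 10. Coupling at both boronate ends of 7 and protodeboronation of the electron-rich polyenyl boronate may compete with the single SN2' coupling. The fallback sets out from 6, 5 and 12 and returns at 14; it builds the chain linearly with one boronate only. Mono-olefination of excess 6 with the anion of 5 should give (2E,4E,6E,8E,10Z)-2,7-dimethyl-11-(4,4,5,5-tetramethyl-1,3,2-dioxaborolan-2-yl)dodeca-2,4,6,8,10-pentaenal F3. Palladium-catalysed anti SN2' coupling of F3 with 12 should give (5R,6R)-5-hydroxy-6,7-didehydro-5,6-dihydro-12'-apo-β-caroten-12'-al F4. Cyclisation with AgNO3 gives (5R,8S)-5,8-epoxy-5,8-dihydro-12'-apo-β-caroten-12'-al F5, and a Horner–Wadsworth–Emmons reaction of F5 with 5 gives 14.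

Step 5. The boron-bearing phosphonate anion may react through its γ-carbon or be held back as a borate complex, so the twofold olefination may stop halfway. The fallback sets out from 3 and 6 and returns at 7; it reverses the polarity so that the carbanion sits on the C10 unit. Alcohol 3 is oxidised (MnO2, CH2Cl2) to (2Z)-3-(4,4,5,5-tetramethyl-1,3,2-dioxaborolan-2-yl)but-2-enal F6. Dialdehyde 6 is reduced (NaBH4) to (2E,4E,6E)-2,7-dimethylocta-2,4,6-triene-1,8-diol F7, converted (CBr4, PPh3) to (2E,4E,6E)-1,8-dibromo-2,7-dimethylocta-2,4,6-triene F8 and then (P(OEt)3, 90 °C) to tetraethyl [(2E,4E,6E)-2,7-dimethylocta-2,4,6-triene-1,8-diyl]bis(phosphonate) F9. Twofold Horner–Wadsworth–Emmons reaction of F9 with F6 (NaN(SiMe3)2, THF) gives 7.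

**Further compounds**

F1 | step 21 | (1S,4R,6S)-1-(iodoethynyl)-2,2,6-trimethyl-7-oxabicyclo[4.1.0]heptan-4-ol | IC#C[C@]12O[C@@]1(C)C[C@H](O)CC2(C)C
F2 | step 21 | (5R,8S,3'R,5'S,6'S)-5,8:5',6'-diepoxy-7',8'-didehydro-5,8,5',6'-tetrahydro-β,β-caroten-3'-ol | CC(/C=C/C=C(\C)[C@@H]1C=C2C(C)(C)CCC[C@@]2(C)O1)=C\C=C\C=C(C)\C=C\C=C(/C)C#C[C@]12O[C@@]1(C)C[C@H](O)CC2(C)C
F3 | step 10 | (2E,4E,6E,8E,10Z)-2,7-dimethyl-11-(4,4,5,5-tetramethyl-1,3,2-dioxaborolan-2-yl)dodeca-2,4,6,8,10-pentaenal | O=C/C(C)=C/C=C/C=C(C)/C=C/C=C(\C)B1OC(C)(C)C(C)(C)O1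
F4 | step 10 | (5R,6R)-5-hydroxy-6,7-didehydro-5,6-dihydro-12'-apo-β-caroten-12'-al | CC(/C=C/C=C(\C)C([H])=[C@@]=C1C(C)(C)CCC[C@@]1(C)O)=C\C=C\C=C(C)\C=O
F5 | step 10 | (5R,8S)-5,8-epoxy-5,8-dihydro-12'-apo-β-caroten-12'-al | CC(/C=C/C=C(\C)[C@@H]1C=C2C(C)(C)CCC[C@@]2(C)O1)=C\C=C\C=C(C)\C=O
F6 | step 5 | (2Z)-3-(4,4,5,5-tetramethyl-1,3,2-dioxaborolan-2-yl)but-2-enal | O=C/C=C(\C)B1OC(C)(C)C(C)(C)O1
F7 | step 5 | (2E,4E,6E)-2,7-dimethylocta-2,4,6-triene-1,8-diol | OC/C(C)=C/C=C/C=C(\C)CO
F8 | step 5 | (2E,4E,6E)-1,8-dibromo-2,7-dimethylocta-2,4,6-triene | BrC/C(C)=C/C=C/C=C(\C)CBr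
F9 | step 5 | tetraethyl [(2E,4E,6E)-2,7-dimethylocta-2,4,6-triene-1,8-diyl]bis(phosphonate) | CCOP(=O)(OCC)C/C(C)=C/C=C/C=C(\C)CP(=O)(OCC)OCC
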